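The numbers in the tables stem from a simulated flask for substances that don't exist; scatter was added.

Divide the rate at which coupling partner becomes target by the rate at which it goes any other way, and time drops out: what remains is a split, a selectivity factor. We assume that this ratio equals a fixed crossover charge over c(substrate).

| flask | substrate | coupling partner | remark | time |
|---|---|---|---|---|
| gamma | 5 mM | 10 mM | run made earlier |  |
| alpha | 58 mM | 10 mM | run made earlier |  |
| theta | 510 mM | 10 mM | run made earlier |  |
| ochre | 6.0 mM | 10.0 mM |  | 20 d |
| violet | 20 mM | 10.0 mM |  | 20 d |
| green | 60 mM | 10.0 mM |  | 20 d |
| red | 200 mM | 10.0 mM |  | 20 d |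
| grey | 500 mM | 10.0 mM |  | 20 d |

- gamma (time / d: target / %): 3.00: 22.1; 6.00: 47.9; 8.00: 57.3; 12.0: 72.8; 15.0: 78.4
- alpha (time / d: target / %): 1.04: 3.2; 2.00: 4.3; 4.00: 7.6; 8.00: 9.5; 15.0: 14.1
- theta (time / d: target / %): 1.25: 2.4; 4.00: 0; 6.00: 1.0; 10.0: 0; 15.0: 1.2

(standard deviation of a reading: 1 percentage point)

- the earlier runs were read with a standard deviation of 1 percentage point
- "hardly changes" means that all values lie within two and a half points (for a concentration: within two and a half percent of the largest)

1. [target] at the end for ochre, violet, green, red, grey, in this order
2. how that number moves from the first to the last of them (rises, then falls / falls, then rises / rises all the way / falls all the way / hardly changes)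

Alpha reads 8.18 mM of target at 15.0 d, from 10 mM of coupling partner. We treat that reading as the final split, so 58 mM times target over the remainder gives, as a reading with alpha's scatter in it, 260 mM: the crossover charge, the c(substrate) at which target and the other way take coupling partner equally. Theta helps little: one point of scatter there, 5.10 mM, is half of the partner charged.

The next run keeps c(coupling partner) at 10.0 mM and the time at 20 d, so the decision is the substrate charge. With substrate in excess, our reckoning puts target at c(coupling partner) times the crossover charge over the sum of crossover charge and c(substrate). That gives 9.29 mM for violet, 8.13 mM for green, 5.66 mM for red and 3.42 mM for grey, while ochre cannot pass its substrate charge of 6.0 mM. In this reckoning violet therefore stands higher than ochre and green, so we would make violet the working charge and run the richer flasks as a test of the ratio.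

The forecast gives 5.2 mM, 8.6 mM, 9 mM, 8 mM and 5.5 mM, a row that rises, then falls, and expects “a broad maximum near 60 mM”. We differ: it places green above violet, and its grey is higher than ours.

    adduct ⇌ target (K = 13.0, k = 0.00660 /h)
    substrate + coupling partner ⇌ adduct (K = 1600 /M, k = 4.70 /M/h)
    substrate + adduct → side product (k = 0.0500 /M/h)

The row comes out 5.09 mM, 8.24 mM, 6.59 mM, 3.61 mM, 1.78 mM; it rises, then falls, with violet highest. Green at 20.0 d holds target 11.0 % and side product 9.69 % of the substrate charged, side product counting double in that percentage. Put on green, the crossover charge of 260 mM gives 8.13 mM of target, and green stands at 6.59 mM. Put on grey, it gives 3.42 mM, and grey stands at 1.78 mM.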